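## Structural features

Rubioncolin C (12) is achiral and consists of two naphthalene-derived units joined through a single ether oxygen. Rings A and B form a 1-naphthol whose ring A is fully substituted: hydroxyl on C1, methyl ester on C2, prenyl on C3 and the ether oxygen on C4, with ring B an unsubstituted benzo ring. Rings C and D form a 1,4-naphthoquinone (carbonyls at C1' and C4', hydrogen on C3', benzo ring D) that carries the ether oxygen on C2'. No stereocentre is present, so the only stereocentres of the route are two transient bridgeheads standing next to the bridging oxygen. The fragile groups are the prenyl alkene (acid, electrophiles, ene partners), the C1 hydroxyl chelated to the ester (an acidic salicylate-type phenol) and, above all, the 2-aryloxyquinone, a redox-active vinylogous aryl ester that nucleophiles cleave by addition–elimination. The real difficulty is the ether: its oxygen sits on C4 between the prenyl-bearing C3 and the peri position C5, on an oxidation-prone hydroquinone, and the quinone oxidation level must be brought in without harming ring A. The key step uses the pattern C1'(O)–C2'(OAr)–C3'(H)–C4'(O) of ring C, which is the carbon chain of a 3-aryloxyfuran: furan C2 and C5 become C1' and C4', the furan oxygen ends as the C1' oxygen, and benzyne delivers the carbons of ring D.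

## Logic of the disconnections

12 to 11: the C4'=O bond is cut, so that the quinone becomes a 2-aryloxy-1-naphthol with a free para position. The naphthol is the direct product of opening an oxygen-bridged cycloadduct, and the electrophilic quinone then appears only in the last step. The forward oxidation must choose the electron-rich naphthol of rings C and D over the chelated, para-blocked naphthol of ring A and leave the prenyl alkene alone.

11 to 9 (through 10): the C4' carbon is reconnected to the C1' oxygen as a bridge and the acetal is restored on the C1 oxygen; in the forward direction the C4'–O bridge bond and the O–CH2 acetal bond are cleaved. This trades the aromaticity of ring C for a bicycle that is recognisably a cycloadduct. The forward step needs acid to ionise the bridge before the enol ether can be solvolysed, and the acetal must leave without damage to the prenyl group or the new naphthol.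

9 to 6 and 8 (from 7): C1'–C8a' and C4'–C4a' are cut. Both bonds of ring C to ring D form in one operation, and the problem is reduced to an aryl 3-furyl ether and a commercial aryne precursor. The forward step demands that 8 meet only the furan diene of 6, which is why the C1 oxygen carries no hydrogen.

6 to 5: the O–CH2 bond of the acetal on the C1 oxygen is cut. The protection is placed after the ether formation because only then are the two hydroxyls already differentiated. The forward alkylation must overcome the hydrogen bond and the steric shielding of this phenol, so complete deprotonation is required.

5 to 3 and 4: the bond between the ether oxygen and furan C3 is cut. This is the only heteroatom–carbon bond joining the halves, and it can be made by copper catalysis from a commercial halide. The forward coupling must arylate the hindered C4 oxygen and not the chelated C1 oxygen, and must keep the hydroquinone from being oxidised.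

3 to 1 and 2: the bond from C3 to the prenyl CH2 is cut. C3 is the only unsubstituted, nucleophilic position of the hydroquinone ring of 1, and both partners are commercial. The forward alkylation must stop at C-allylation and not go on to cyclise onto the neighbouring C4 hydroxyl.

## Other disconnections considered

Alternative 1: The cut is C2–C3 of ring A, leading back to the ortho-alkynyl benzoylacetate A1. In the forward sense Ph3PAuNTf2 would activate the alkyne of A1, the enol carbon would attack the alkyne carbon remote from the arene (6-endo-dig Conia-ene closure), and tautomerisation would give the naphthol A2.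
- In favour: a catalytic isomerisation without by-product, near room temperature, that places ester and prenyl group unambiguously on a newly formed benzenoid ring.
- Against it here: ring A with both oxygens and the ester is already available as 1, whereas A2 lacks the C4 oxygen and would need a para-oxygenation sequence merely to reach 3. A1 itself requires an alkyne coupling and an acylation. Its skipped enyne (alkyne–CH2–alkene) invites isomerisation, enyne cycloisomerisation and 5-exo closure beside the desired path.
- Comparison: in atom economy and in needing no protecting group for its key step this alternative is the better of the two, and it is the equal of the aryne cycloaddition in mildness. Structurally it builds the half of 12 that poses no problem and leaves the ether and the quinone unsolved. In step economy it is clearly behind, since it spends several steps on a compound the chosen plan reaches in one.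

Alternative 2: The cuts are C1–C2 and C2–C3, removing the ester-bearing carbon from ring A and leading back to the indene bis-silyl ether A3 and methyl bromodiazoacetate A4. In the forward sense Rh2(esp)2 would decompose A4, the carbenoid would cyclopropanate the silyl enol ether double bond of A3, and opening of the bromocyclopropane with loss of HBr would expand the five-membered ring to the naphthoate A5. Desilylation of A5 would give 3.
- In favour: a one-carbon insertion that installs the ester between the two oxygenated carbons with the prenyl group already in place.
- Against it here: A3 is a prenylated, partly reduced and doubly silylated indanedione derivative that would itself take several steps. The electrophilic carbenoid could also cyclopropanate the electron-rich prenyl alkene. A4 is thermally labile and must be made and used cold.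
- Comparison: the ring expansion is the equal of the chosen key step in the number of skeletal bonds formed (two) and is arguably the more inventive. It converges on the same compound 3 that a single Friedel–Crafts step gives from 1, so in step economy it cannot compete. Like alternative 1 it leaves the ether and the quinone untouched, and it would have to be combined with the chosen key step rather than replace it.

Alternative 3: The cut is C4'–C4a' of ring C, leading back to the 4-hydroxy-4-phenylcyclobutenone A6 that carries the aryloxy group on the ring carbon next to the carbinol. In the forward sense heating in xylene would open A6 to a vinylketene, the ketene carbon would bond to the ortho carbon of the phenyl group, and tautomerisation would give the aryloxy-naphthalenediol A7. Mild oxidation of A7 would give 12.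
- In favour: ring C arrives at the hydroquinone level with both oxygens in place, so the final oxidation is trivial and fully selective. This is better than the oxidation of a naphthol in the chosen plan. The key step needs no reagent, and the regiochemistry is fixed by the precursor.
- Against it here: A6 would have to be assembled on the C4 oxygen of 3 by a vinylogous acylation with a four-membered-ring dione and a 1,2-addition of a phenyl nucleophile. That addition must spare the methyl ester and the acidic C1 hydroxyl, must choose the right carbonyl and must not expel the aryloxide. Prolonged heating near 140 °C is needed in the presence of the prenyl group.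
- Comparison: on paper this alternative is one step shorter from 3 and has the better endgame; both are points in its favour. The chosen plan is the safer in chemoselectivity, because an aryne and a furan ignore the ester where an aryl-metal reagent does not. It also rests on commercial partners throughout, and it forms two skeletal bonds in its key step against one.

Key step: step 4

Remarks on the chemistry:
- Locants of the naphthoate unit (rings A and B) are unprimed, those of the quinone unit (rings C and D) are primed, and prenyl stands for 3-methylbut-2-en-1-yl.
- 9 is assumed to form as a racemate. Both of its stereocentres disappear in step 5 and 12 is achiral.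
- The structures of 6 and 9 were checked atom by atom against 12 and need no correction; the bridgehead hydrogens of 9 are necessarily cis.
- The MOM ether on the C1 oxygen of 6 is kept on purpose. A free chelated phenol would be arylated by 8 and close onto the ester, a silyl ether would not survive fluoride, and an acyl mask would need basic cleavage in the presence of an air-sensitive naphthol.
- The improvement made is in the unmasking (step 5), which is staged so that the bridge is opened before any protic nucleophile is admitted.

## Route

Step 1
Reactants: 1 methyl 1,4-dihydroxy-2-naphthoate; 2 2-methylbut-3-en-2-ol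
Product: 3 methyl 1,4-dihydroxy-3-prenyl-2-naphthoate
Conditions: BF3·OEt2 (0.5 equiv), dioxane, rt, Ar
Reagents that add atoms: none
Why: Friedel–Crafts allylation of a naphthohydroquinone: BF3 ionises the tertiary allylic alcohol to the dimethylallyl cation, which is attacked through its unhindered primary terminus by C3, the only free position of ring A and ortho to the non-chelated C4 hydroxyl. A near-stoichiometric amount of 2 and a short reaction time should keep the product from cyclising onto the C4 oxygen.

Step 2
Reactants: 3 methyl 1,4-dihydroxy-3-prenyl-2-naphthoate; 4 3-bromofuran
Product: 5 methyl 4-(furan-3-yloxy)-1-hydroxy-3-prenyl-2-naphthoate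
Conditions: CuI (10 mol %), picolinic acid (20 mol %), K3PO4, DMSO, 90 °C, Ar (degassed, sealed tube)
Reagents that add atoms: none
Why: Ullmann-type C–O coupling: the ligated copper phenoxide takes up the C–Br bond of 4 and reductive elimination forms the bond from oxygen to furan C3. The C1 oxygen is held in the hydrogen bond to the ester and, once deprotonated, forms an O,O-chelate of the β-keto-ester type that acts as a ligand and not as a nucleophile, so the more electron-rich C4 phenoxide should be the one arylated. Strict exclusion of oxygen keeps the hydroquinone from going to the quinone.

Step 3
Reactants: 5 methyl 4-(furan-3-yloxy)-1-hydroxy-3-prenyl-2-naphthoate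
Product: 6 methyl 4-(furan-3-yloxy)-1-(methoxymethoxy)-3-prenyl-2-naphthoate
Conditions: NaH, MOMCl, DMF, 0 °C → rt
Reagents that add atoms: chloromethyl methyl ether (MOMCl), COCCl
Why: Williamson-type O-alkylation: NaH deprotonates the chelated C1 hydroxyl completely and the free phenoxide displaces chloride from the reactive α-chloro ether. Furan, prenyl group and ester are inert to these conditions.

Step 4
Reactants: 6 methyl 4-(furan-3-yloxy)-1-(methoxymethoxy)-3-prenyl-2-naphthoate; 7 2-(trimethylsilyl)phenyl trifluoromethanesulfonate
Product: 9 methyl 4-{[(1S*,4S*)-1,4-dihydro-1,4-epoxynaphthalen-2-yl]oxy}-1-(methoxymethoxy)-3-prenyl-2-naphthoate (racemic), via benzyne 8 (not isolated)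
Conditions: 7 (1.3 equiv), CsF (3 equiv), MeCN, rt
Reagents that add atoms: none
Why: Fluoride attacks the silicon of 7 and triflate leaves from the neighbouring carbon, so that benzyne 8 is released slowly, at the rate at which CsF dissolves in MeCN. 8 then adds suprafacially across furan C2 and C5 of 6 in a concerted aryne Diels–Alder reaction; the closest known reaction type is the [4+2] cycloaddition of arynes from ortho-silylaryl triflates with furans. The bonds C1'–C8a' and C4'–C4a' form in the same step, so ring C closes by cycloaddition of the two diene termini onto the two aryne carbons, not by an exo or endo cyclisation, and it emerges as the six-membered carbocycle of a 7-oxabicyclo[2.2.1]heptadiene. The bridgehead stereocentres C1' and C4' are fixed relative to each other by the oxygen bridge, which can span only one face; the two faces of the furan are enantiotopic and nothing distinguishes them, so 9 should be racemic, which is immaterial because both centres vanish in step 5. No regiochemical question arises because 8 is symmetric. The selectivity needed is chemoselectivity: the electron-rich 3-aryloxyfuran is by far the best 4π partner in 6, ahead of an ene reaction at the prenyl group or addition to a naphthalene ring, and the MOM ether removes the phenoxide that would otherwise be arylated and close onto the ester. Only a small excess of 7 is used so that the enol ether of 9 is not attacked by a second aryne; 9 is a vinylogous acetal and should be filtered through base-washed silica or carried on crude.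

Step 5
Reactants: 9 methyl 4-{[(1S*,4S*)-1,4-dihydro-1,4-epoxynaphthalen-2-yl]oxy}-1-(methoxymethoxy)-3-prenyl-2-naphthoate
Product: 11 methyl 1-hydroxy-4-[(1-hydroxynaphthalen-2-yl)oxy]-3-prenyl-2-naphthoate, via MOM-protected aryloxynaphthol 10 (not isolated)
Conditions: camphorsulfonic acid (10 mol %), CH2Cl2, 0 °C; then MeOH, HCl (1.25 M in MeOH), rt, Ar
Reagents that add atoms: none
Why: Acid-catalysed isomerisation of a 1,4-epoxy-1,4-dihydronaphthalene to a 1-naphthol: the C4'–O bond is a vinylogous acetal bond (ArO–C2'=C3'–C4'–O) and ionises to a benzylic allyl cation stabilised by the aryloxy oxygen, and loss of the C1' proton aromatises ring C to 10 and erases both stereocentres. Methanol is admitted only after the enol ether has become an inert diaryl ether; the chelation-activated MOM ether is then cleaved by acetal exchange, the methoxymethyl cation being trapped by the solvent and not by the naphthol. The opposite sense of bridge opening would be harmless, because that naphthol would be oxidised to the same quinone.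

Step 6
Reactants: 11 methyl 1-hydroxy-4-[(1-hydroxynaphthalen-2-yl)oxy]-3-prenyl-2-naphthoate
Product: 12 rubioncolin C, methyl 4-[(1,4-dioxo-1,4-dihydronaphthalen-2-yl)oxy]-1-hydroxy-3-prenyl-2-naphthoate
Conditions: (KSO3)2NO (2.5 equiv), KH2PO4, H2O/acetone, 0 °C → rt
Reagents that add atoms: potassium nitrosodisulfonate (KSO3)2NO, [K+].[K+].[O]N(S(=O)(=O)[O-])S(=O)(=O)[O-]
Why: Teuber oxidation of a 1-naphthol to a 1,4-naphthoquinone: the nitroxyl radical removes the hydroxyl hydrogen of the electron-rich C1' naphthol, a second equivalent couples at the free para position C4', and loss of imidodisulfonate leaves the C4' carbonyl. The naphthol of ring A is deactivated by the ester and its hydrogen bond and has no free para position, and the prenyl alkene is not attacked by this one-electron oxidant.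

## Compound list

1 | methyl 1,4-dihydroxy-2-naphthoate | COC(=O)c1cc(O)c2ccccc2c1O | starting material
2 | 2-methylbut-3-en-2-ol | CC(C)(O)C=C | starting material
3 | methyl 1,4-dihydroxy-3-prenyl-2-naphthoate | COC(=O)c1c(CC=C(C)C)c(O)c2ccccc2c1O | intermediate
4 | 3-bromofuran | Brc1ccoc1 | starting material
5 | methyl 4-(furan-3-yloxy)-1-hydroxy-3-prenyl-2-naphthoate | COC(=O)c1c(CC=C(C)C)c(Oc2ccoc2)c2ccccc2c1O | intermediate
6 | methyl 4-(furan-3-yloxy)-1-(methoxymethoxy)-3-prenyl-2-naphthoate | COCOc1c(C(=O)OC)c(CC=C(C)C)c(Oc2ccoc2)c2ccccc12 | intermediate
7 | 2-(trimethylsilyl)phenyl trifluoromethanesulfonate | C[Si](C)(C)c1ccccc1OS(=O)(=O)C(F)(F)F | starting material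
8 | benzyne (not isolated) | C1=CC=CC#C1 | intermediate
9 | methyl 4-{[(1S*,4S*)-1,4-dihydro-1,4-epoxynaphthalen-2-yl]oxy}-1-(methoxymethoxy)-3-prenyl-2-naphthoate (racemic, one enantiomer drawn) | COCOc1c(C(=O)OC)c(CC=C(C)C)c(OC3=C[C@@H]4O[C@H]3c3ccccc34)c2ccccc12 | intermediate
10 | methyl 4-[(1-hydroxynaphthalen-2-yl)oxy]-1-(methoxymethoxy)-3-prenyl-2-naphthoate (not isolated) | COCOc1c(C(=O)OC)c(CC=C(C)C)c(Oc3ccc4ccccc4c3O)c2ccccc12 | intermediate
11 | methyl 1-hydroxy-4-[(1-hydroxynaphthalen-2-yl)oxy]-3-prenyl-2-naphthoate | COC(=O)c1c(CC=C(C)C)c(Oc3ccc4ccccc4c3O)c2ccccc2c1O | intermediate
12 | rubioncolin C | COC(=O)c1c(CC=C(C)C)c(OC2=CC(=O)c3ccccc3C2=O)c2ccccc2c1O | target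

## Step count and least certain steps

Total step count: 6. Longest linear sequence: 6 steps (1 → 3 → 5 → 6 → 9 → 11 → 12); 2, 4 and 7 enter as commercial partners.

Step 4 (key step). The aryne may be diverted into an ene reaction with the prenyl group or into a second addition to the enol ether of the cycloadduct, and the bridge may open prematurely on silica gel. The first two cost material; the third only anticipates step 5. Fallback: the cycloaddition is given up and the quinone ring is introduced ready-made. Setting out from 3, the C4 phenoxide (K2CO3, DMF, rt, Ar) would displace bromide from commercial 2-bromo-1,4-naphthoquinone by addition–elimination, the classical way to 2-aryloxy-1,4-naphthoquinones, and the route is rejoined directly at 12. No new compound arises on this way (F0).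

Step 2. The doubly deprotonated hydroquinone may be oxidised by traces of air, the chelating C1 oxygen may sequester copper, and the hindered C4 phenoxide may couple only slowly with an electron-rich heteroaryl bromide. Fallback: the hydroxyls are differentiated by protection before the coupling, and the coupling is changed to an oxidative one at room temperature.
- Setting out from 3, acetylation of the more reactive C4 hydroxyl (Ac2O, pyridine, 0 °C) would give methyl 4-acetoxy-1-hydroxy-3-prenyl-2-naphthoate F1.
- MOM protection (NaH, MOMCl, DMF, 0 °C) would give methyl 4-acetoxy-1-(methoxymethoxy)-3-prenyl-2-naphthoate F2.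
- Methanolysis (K2CO3, MeOH, 0 °C) would give methyl 4-hydroxy-1-(methoxymethoxy)-3-prenyl-2-naphthoate F3.
- Chan–Lam coupling of F3 with furan-3-ylboronic acid (Cu(OAc)2, pyridine, 4 Å molecular sieves, CH2Cl2, air, rt) rejoins the route at 6.

Step 5. Solvolysis at the enol ether could compete with ionisation of the bridge and detach the aryloxy group. The cation released from the MOM group could alkylate the very nucleophilic new naphthol. Prolonged acid could add across the prenyl alkene. Fallback: the acetal is replaced by a group that leaves without acid.
- Setting out from 5, allylation (allyl bromide, K2CO3, DMF) would give methyl 1-(allyloxy)-4-(furan-3-yloxy)-3-prenyl-2-naphthoate F4.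
- The cycloaddition with 7 and CsF would give methyl 1-(allyloxy)-4-{[(1S*,4S*)-1,4-dihydro-1,4-epoxynaphthalen-2-yl]oxy}-3-prenyl-2-naphthoate F5.
- Catalytic camphorsulfonic acid in CH2Cl2 would give methyl 1-(allyloxy)-4-[(1-hydroxynaphthalen-2-yl)oxy]-3-prenyl-2-naphthoate F6.
- Allyl transfer to morpholine with Pd(PPh3)4 (zerovalent palladium, THF, rt) rejoins the route at 11.

Step 6. Oxidation may not stay on the C/D naphthol: attack on the chelated ring A naphthol would expel the aryloxy group, and the aryloxyquinone may be hydrolysed in the aqueous buffer. Fallback: the ring A hydroxyl stays masked through the oxidation. Setting out from 10, isolated by stopping step 5 after its aprotic first stage, oxidation with (KSO3)2NO would give methyl 4-[(1,4-dioxo-1,4-dihydronaphthalen-2-yl)oxy]-1-(methoxymethoxy)-3-prenyl-2-naphthoate F7. Anhydrous cleavage of its MOM ether (CF3CO2H, CH2Cl2, 0 °C), now on a substrate without a nucleophilic ring, rejoins the route at 12.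

## Further compounds

F0 | step 4 | none | none
F1 | step 2 | methyl 4-acetoxy-1-hydroxy-3-prenyl-2-naphthoate | COC(=O)c1c(CC=C(C)C)c(OC(C)=O)c2ccccc2c1O
F2 | step 2 | methyl 4-acetoxy-1-(methoxymethoxy)-3-prenyl-2-naphthoate | COCOc1c(C(=O)OC)c(CC=C(C)C)c(OC(C)=O)c2ccccc12
F3 | step 2 | methyl 4-hydroxy-1-(methoxymethoxy)-3-prenyl-2-naphthoate | COCOc1c(C(=O)OC)c(CC=C(C)C)c(O)c2ccccc12
F4 | step 5 | methyl 1-(allyloxy)-4-(furan-3-yloxy)-3-prenyl-2-naphthoate | C=CCOc1c(C(=O)OC)c(CC=C(C)C)c(Oc2ccoc2)c2ccccc12
F5 | step 5 | methyl 1-(allyloxy)-4-{[(1S*,4S*)-1,4-dihydro-1,4-epoxynaphthalen-2-yl]oxy}-3-prenyl-2-naphthoate (racemic, one enantiomer drawn) | C=CCOc1c(C(=O)OC)c(CC=C(C)C)c(OC3=C[C@@H]4O[C@H]3c3ccccc34)c2ccccc12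
F6 | step 5 | methyl 1-(allyloxy)-4-[(1-hydroxynaphthalen-2-yl)oxy]-3-prenyl-2-naphthoate | C=CCOc1c(C(=O)OC)c(CC=C(C)C)c(Oc3ccc4ccccc4c3O)c2ccccc12
F7 | step 6 | methyl 4-[(1,4-dioxo-1,4-dihydronaphthalen-2-yl)oxy]-1-(methoxymethoxy)-3-prenyl-2-naphthoate | COCOc1c(C(=O)OC)c(CC=C(C)C)c(OC3=CC(=O)c4ccccc4C3=O)c2ccccc12
A1 | alternative 1 | methyl 3-[2-(5-methylhex-4-en-1-yn-1-yl)phenyl]-3-oxopropanoate | COC(=O)CC(=O)c1ccccc1C#CCC=C(C)C
A2 | alternative 1 | methyl 1-hydroxy-3-prenyl-2-naphthoate | COC(=O)c1c(CC=C(C)C)cc2ccccc2c1O
A3 | alternative 2 | 1,3-bis(tert-butyldimethylsilyloxy)-2-prenyl-1H-indene (racemic) | CC(C)=CCC1=C(O[Si](C)(C)C(C)(C)C)c2ccccc2C1O[Si](C)(C)C(C)(C)C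
A4 | alternative 2 | methyl bromodiazoacetate | COC(=O)C(Br)=[N+]=[N-]
A5 | alternative 2 | methyl 1,4-bis(tert-butyldimethylsilyloxy)-3-prenyl-2-naphthoate | COC(=O)c1c(CC=C(C)C)c(O[Si](C)(C)C(C)(C)C)c2ccccc2c1O[Si](C)(C)C(C)(C)C
A6 | alternative 3 | methyl 1-hydroxy-4-[(4-hydroxy-3-oxo-4-phenylcyclobut-1-en-1-yl)oxy]-3-prenyl-2-naphthoate (racemic) | COC(=O)c1c(CC=C(C)C)c(OC3=CC(=O)C3(O)c3ccccc3)c2ccccc2c1O
A7 | alternative 3 | methyl 4-[(1,4-dihydroxynaphthalen-2-yl)oxy]-1-hydroxy-3-prenyl-2-naphthoate | COC(=O)c1c(CC=C(C)C)c(Oc2cc(O)c3ccccc3c2O)c2ccccc2c1O
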